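(The readings were computed with made-up constants; the scatter is artificial.)

At 0.50 M of starting complex, two exchanges consume 1.00 M of incoming ligand. West and north are charged with 0.600 M and 0.250 M, less than that. North-west has 2.00 M, so starting complex is the limiting reagent there and [incoming ligand] stays at or above a floor of 1.00 M.

| flask | starting complex | incoming ligand | remark | time |
|---|---|---|---|---|
| violet | 0.50 M | 0.28 M | run made earlier |  |
| green | 0.50 M | 2.7 M | run made earlier |  |
| west | 0.50 M | 0.600 M |  | 15 min |
| north-west | 0.50 M | 2.00 M |  | 15 min |
| north | 0.50 M | 0.250 M |  | 15 min |

| run | time / min | complex with two exchanged / % | starting complex / % |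
|---|---|---|---|
| violet | 0.833 | 0 | 92.6 |
| violet | 1.33 | 1.3 | 89.7 |
| violet | 2.00 | 3.3 | 84.7 |
| violet | 3.00 | 4.8 | 79.7 |
| violet | 5.00 | 8.9 | 73.0 |
| violet | 6.00 | 10.5 | 71.2 |
| violet | 10.0 | 14.6 | 65.0 |
| green | 1.50 | 56.6 | 27.7 |
| green | 3.00 | 82.7 | 10.9 |
| green | 5.00 | 94.8 | 3.1 |
| green | 6.00 | 97.1 | 1.6 |
| green | 8.00 | 98.9 | 0.9 |
| green | 10.0 | 99.0 | 0 |

(scatter of a reading: 0.5 percentage points)

- which of these holds the largest part of the starting complex at the end of west (complex with two exchanged / complex with one exchanged / starting complex)
- which of these holds the largest part of the starting complex at the end of north-west (complex with two exchanged / complex with one exchanged / starting complex)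
- which of these holds the largest part of the starting complex at the end of north (complex with two exchanged / complex with one exchanged / starting complex)
- amount of complex with two exchanged at the end of north-west, in percent of the starting complex charged



The green run has a floor of 1.70 M. Its starting complex falls from 27.7% to 3.1% between 1.50 min and 5.00 min, which reads as 0.368 /M/min when reckoned on the floor. Treating the decay as pseudo-first-order gives the floor life, the half-life of starting complex with [incoming ligand] held at its floor: 1.88 min in north-west. The 15 min of north-west is 7.98 floor lives, which by this reckoning leaves about 0.400% of starting complex.

The forecast names complex with two exchanged for west, complex with two exchanged for north-west and starting complex for north, with 99.5% in north-west, on the grounds “ligand in excess”.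

The flasks give complex with two exchanged for west, complex with two exchanged for north-west and starting complex for north, with 99.1% in north-west.

    starting complex + incoming ligand → leaving ligand + complex with one exchanged (k = 0.360 /M/min)
    complex with one exchanged + incoming ligand → leaving ligand + complex with two exchanged (k = 0.920 /M/min)
    complex with two exchanged → over-reaction product (k = 4.80 × 10⁻⁴ /min)

In north-west, the first step has 81% of its turnover behind it by 3.00 min, and [incoming ligand] is 52.1% of its charge by 7.50 min. The loss to over-reaction product in north-west runs on, with a half-life of 24 h, long against 15 min, and reaches 0.593%. Starting complex in north-west ends at 0.203%, about half of the reckoned amount.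

For a neighbour of north-west charged with 1.2 M of incoming ligand, the floor is 0.200 M and the floor life 9.42 min, which by the same reckoning leaves about 33.2% of starting complex. That neighbour holds 6.6% at 15 min, less than the reckoned amount, with 88.8% of complex with two exchanged.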